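**Strategy.** The cyclopenta[c]pyridine is read as an intramolecular Bohlmann–Rahtz product. In the pyridine ring (N2, C1, C7a, C4a, C4, C3), N2–C1=C7a–C7=O is an enaminone whose nucleophilic carbon is C7a, and C4a≡C4–C3=O is an alkynone that carries the dienyl chain; C7a and C4a are also the two ring-fusion atoms of the cyclopentanone (C4a, C5, C6, C7, C7a). One treatment with NH4OAc therefore forms N2–C1, C7a–C4a and N2–C3 and closes both rings, leaving the quaternary centres C5 and C6 untouched. The precursor is an open chain: dimethylamino enaminone, bis(triethylsilyl)-protected C5–C6 diol ester, dienyl ynone.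

Key step: step 12

Remark: atom labels (C1, N2, C3, C4, C4a, C5, C6, C7, C7a) follow the cyclopenta[c]pyridine numbering of the target and are kept for the corresponding atoms of open-chain intermediates; commercial solutions of LiN(iPr)2, LiN(SiMe3)2 and HC≡CMgBr are used as supplied.

**Step 1**
Reactants: 1 (R)-lactic acid; 2 pivalaldehyde
Product: 3 (2R,5R)-2-tert-butyl-5-methyl-1,3-dioxolan-4-one (cis isomer)
Conditions: TsOH·H2O (cat.), H2SO4 (trace), pentane, reflux with azeotropic removal of water; crystallisation from pentane at −78 °C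
Reagents that add atoms: none
Why: Acid-catalysed acetalisation in which the acetal centre equilibrates toward the cis (2R,5R) isomer, obtained pure by low-temperature crystallisation while the lactate centre is untouched.

**Step 2**
Reactants: 3 (2R,5R)-2-tert-butyl-5-methyl-1,3-dioxolan-4-one; 4 dimethyl oxalate
Product: 6 methyl 2-[(2R,4S)-2-tert-butyl-4-methyl-5-oxo-1,3-dioxolan-4-yl]-2-oxoacetate, via lithium enolate 5 (not isolated)
Conditions: LiN(iPr)2, THF, −78 °C; cannulated into (CO2Me)2 (3 equiv), THF, −78 °C; AcOH, −78 °C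
Reagents that add atoms: none
Why: Claisen-type C-acylation of the lithium enolate by excess oxalate; the electrophile enters trans to the tert-butyl group, so hydrogen is replaced with retention (self-regeneration of the stereocentre) and the future C6 is fixed, the cold acidic quench protecting the non-enolisable keto ester from retro-Claisen cleavage.

**Step 3**
Reactants: 6 methyl 2-[(2R,4S)-2-tert-butyl-4-methyl-5-oxo-1,3-dioxolan-4-yl]-2-oxoacetate
Product: 7 methyl (2R)-2-[(2R,4S)-2-tert-butyl-4-methyl-5-oxo-1,3-dioxolan-4-yl]-2-hydroxybut-3-ynoate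
Conditions: MgBr2·OEt2, CH2Cl2, −78 °C; HC≡CMgBr (THF), −78 °C; AcOH, −78 °C
Reagents that add atoms: ethynylmagnesium bromide, C#C[Mg]Br
Why: Grignard 1,2-addition to the ketone, by far the most electrophilic carbonyl; magnesium chelated between the ketone oxygen and the lactone carbonyl oxygen (six-membered 1,3-dicarbonyl chelate) fixes the C5–C6 rotamer, and the acetylide should add to C5 past the small ring oxygen on the face away from the C6 methyl group, giving 5R by 1,2-induction from C6.

**Step 4**
Reactants: 7 methyl (2R)-2-[(2R,4S)-2-tert-butyl-4-methyl-5-oxo-1,3-dioxolan-4-yl]-2-hydroxybut-3-ynoate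
Product: 8 methyl (2R)-2-[(2R,4S)-2-tert-butyl-4-methyl-5-oxo-1,3-dioxolan-4-yl]-2-(triethylsilyloxy)but-3-ynoate
Conditions: Et3SiOTf, 2,6-lutidine, CH2Cl2, −40 → 0 °C
Reagents that add atoms: triethylsilyl trifluoromethanesulfonate, CC[Si](CC)(CC)OS(=O)(=O)C(F)(F)F
Why: Silyl triflate silylation of a hindered tertiary alcohol; capping the C5 oxygen shuts down retro-aldol cleavage and hydroxyl-assisted attack on the neighbouring methyl ester in the next step.

**Step 5**
Reactants: 8 methyl (2R)-2-[(2R,4S)-2-tert-butyl-4-methyl-5-oxo-1,3-dioxolan-4-yl]-2-(triethylsilyloxy)but-3-ynoate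
Product: 9 methyl (2R,3S)-2-ethynyl-3-hydroxy-4-[methoxy(methyl)amino]-3-methyl-4-oxo-2-(triethylsilyloxy)butanoate
Conditions: MeNHOMe·HCl, AlMe3, CH2Cl2, 0 °C → rt; aq. potassium sodium tartrate
Reagents that add atoms: N,O-dimethylhydroxylamine hydrochloride, CNOC.Cl
Why: Aluminium amide aminolysis of the acylal-type lactone, whose strained, acyloxy-activated carbonyl should react far faster than the methyl ester buried between two fully substituted carbons; work-up of the hemiacetal aluminate releases pivalaldehyde and the C6 hydroxyl without touching either stereocentre.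

**Step 6**
Reactants: 9 methyl (2R,3S)-2-ethynyl-3-hydroxy-4-[methoxy(methyl)amino]-3-methyl-4-oxo-2-(triethylsilyloxy)butanoate
Product: 10 methyl (2R,3S)-2-ethynyl-4-[methoxy(methyl)amino]-3-methyl-4-oxo-2,3-bis(triethylsilyloxy)butanoate
Conditions: Et3SiOTf (excess), 2,6-lutidine, CH2Cl2, 0 °C → rt
Reagents that add atoms: triethylsilyl trifluoromethanesulfonate, CC[Si](CC)(CC)OS(=O)(=O)C(F)(F)F
Why: Second silyl triflate silylation, now of the C6 tertiary alcohol, gives the open-chain bis(triethylsilyl) ether that later blocks furanone formation and retro-aldol cleavage.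

**Step 7**
Reactants: 10 methyl (2R,3S)-2-ethynyl-4-[methoxy(methyl)amino]-3-methyl-4-oxo-2,3-bis(triethylsilyloxy)butanoate
Product: 12 methyl (2R,3S,5E)-6-(dimethylamino)-2-ethynyl-3-methyl-4-oxo-2,3-bis(triethylsilyloxy)hex-5-enoate, via terminal ynone 11 (not isolated)
Conditions: HC≡CMgBr (5 equiv), THF, 0 °C → rt; AcOH, −20 °C; Me2NH (2 M in THF, excess), 0 °C → rt
Reagents that add atoms: ethynylmagnesium bromide, C#C[Mg]Br; dimethylamine, CNC
Why: Grignard acyl substitution on the N-methoxy-N-methylamide stops at the ketone because the magnesium-chelated tetrahedral adduct survives until the quench and alkynyl Grignard reagents leave the hindered methyl ester alone; conjugate addition of the secondary amine to the terminal ynone then gives the E enaminone while the unactivated C5 ethynyl group does not react.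

**Step 8**
Reactants: 13 (S)-2-methylbutan-1-ol
Product: 14 (S)-2-methylbutanal (kept as a dried CH2Cl2 solution and used at once)
Conditions: TEMPO (cat.), PhI(OAc)2, CH2Cl2, 0 °C → rt; aq. NaHCO3 wash
Reagents that add atoms: none
Why: Oxoammonium-mediated (TEMPO-catalysed) alcohol oxidation under base-free conditions stops at the aldehyde and keeps the epimerisable α-stereocentre intact.

**Step 9**
Reactants: 14 (S)-2-methylbutanal
Product: 15 (2E,4S)-2,4-dimethylhex-2-enal
Conditions: Ph3P=C(CH3)CHO, toluene, 80 °C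
Reagents that add atoms: 2-(triphenylphosphoranylidene)propanal, CC(C=O)=P(c1ccccc1)(c1ccccc1)c1ccccc1
Why: Wittig olefination with a formyl-stabilised ylide under neutral conditions gives the E trisubstituted enal directly and does not epimerise the allylic stereocentre.

**Step 10**
Reactants: 15 (2E,4S)-2,4-dimethylhex-2-enal
Product: 16 (2E,4E,6S)-N-methoxy-N,4,6-trimethylocta-2,4-dienamide
Conditions: (EtO)2P(O)CH2C(O)N(OMe)Me (1.2 equiv), NaH (1.1 equiv), THF, 0 °C → rt
Reagents that add atoms: diethyl {2-[methoxy(methyl)amino]-2-oxoethyl}phosphonate, CCOP(=O)(CC(=O)N(C)OC)OCC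
Why: Horner–Wadsworth–Emmons olefination with the amide-stabilised phosphonate anion gives the E,E dienamide, and keeping NaH below the amount of phosphonate leaves no free base that could deconjugate the enal.

**Step 11**
Reactants: 12 methyl (2R,3S,5E)-6-(dimethylamino)-2-ethynyl-3-methyl-4-oxo-2,3-bis(triethylsilyloxy)hex-5-enoate; 16 (2E,4E,6S)-N-methoxy-N,4,6-trimethylocta-2,4-dienamide
Product: 18 methyl (2R,3S,5E)-6-(dimethylamino)-2-[(4E,6E,8S)-6,8-dimethyl-3-oxodeca-4,6-dien-1-yn-1-yl]-3-methyl-4-oxo-2,3-bis(triethylsilyloxy)hex-5-enoate, via lithium acetylide 17 (not isolated)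
Conditions: LiN(SiMe3)2 (1.0 equiv), THF, −78 °C; then 16, −78 → −20 °C; AcOH, −78 °C
Reagents that add atoms: none
Why: Deprotonation of the terminal alkyne (the only acidic site, since ester and enaminone have no α-hydrogen) and acylation of the lithium acetylide by the N-methoxy-N-methylamide, whose chelated tetrahedral adduct releases the ynone only on quenching, so 1,2-addition occurs once and the diene geometry and all stereocentres stay untouched.

**Step 12**
Reactants: 18 methyl (2R,3S,5E)-6-(dimethylamino)-2-[(4E,6E,8S)-6,8-dimethyl-3-oxodeca-4,6-dien-1-yn-1-yl]-3-methyl-4-oxo-2,3-bis(triethylsilyloxy)hex-5-enoate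
Product: 21 methyl (5R,6S)-3-[(1E,3E,5S)-3,5-dimethylhepta-1,3-dien-1-yl]-6-methyl-7-oxo-5,6-bis(triethylsilyloxy)-6,7-dihydro-5H-cyclopenta[c]pyridine-5-carboxylate, via primary enaminone 19 (not isolated), via aminodienone 20 (not isolated)
Conditions: NH4OAc (10 equiv), MeOH–AcOH (5:1), 50 → 65 °C
Reagents that add atoms: ammonium acetate, CC(=O)[O-].[NH4+]
Why: Proposed new method: ammonia released from NH4OAc exchanges with the dimethylamino group by addition–elimination at C1 to give primary enaminone 19, whose nucleophilic carbon C7a adds to the alkynone β-carbon C4a and, after proton transfer, gives the push–pull aminodienone 20, in which N2 condenses with the C3 ketone and water is lost; the closest known reaction type is the intermolecular Bohlmann–Rahtz pyridine synthesis from an enaminone, an alkynone and NH4OAc under acid catalysis, and what is new is that both partners sit in one chain so that the Michael step also closes a carbocycle. The cyclopentanone ring (C4a, C5, C6, C7, C7a) closes in 5-exo-dig mode and the pyridine ring (N2, C1, C7a, C4a, C4, C3) closes in 6-exo-trig mode followed by aromatising dehydration. No stereocentre is created, and C5 and C6, being quaternary and silyl-protected, can neither epimerise nor undergo retro-aldol cleavage. The step needs carbon instead of nitrogen attack on the alkynone, which the ring size secures (five-membered for C7a, seven-membered for N2), and it needs the C4a=C4 double bond with the acyl group on the side of C7a, which should be reached because this bond rotates easily in the protonated push–pull system and the bulky C5 centre disfavours the other isomer. The two triethylsilyl ethers keep the C6 and C5 oxygens from adding to C1 (furanone or pyranone formation), and the two adjacent quaternary carbons fold the chain for ring closure.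

**Step 13**
Reactants: 21 methyl (5R,6S)-3-[(1E,3E,5S)-3,5-dimethylhepta-1,3-dien-1-yl]-6-methyl-7-oxo-5,6-bis(triethylsilyloxy)-6,7-dihydro-5H-cyclopenta[c]pyridine-5-carboxylate
Product: 22 methyl (5R,6S)-3-[(1E,3E,5S)-3,5-dimethylhepta-1,3-dien-1-yl]-5,6-dihydroxy-6-methyl-7-oxo-6,7-dihydro-5H-cyclopenta[c]pyridine-5-carboxylate (CNP0086933.1)
Conditions: HF·pyridine, pyridine, THF, 0 °C → rt
Reagents that add atoms: none
Why: Fluoride-mediated desilylation under buffered, weakly acidic conditions removes both tertiary triethylsilyl ethers without exposing the β-hydroxy ketone and α-hydroxy ketone motifs of the product to base, which would invite retro-aldol cleavage or α-ketol rearrangement.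

**Compound list**
1 | (R)-lactic acid | C[C@@H](O)C(=O)O | starting material
2 | pivalaldehyde (2,2-dimethylpropanal) | CC(C)(C)C=O | starting material
3 | (2R,5R)-2-tert-butyl-5-methyl-1,3-dioxolan-4-one (cis) | C[C@H]1O[C@@H](C(C)(C)C)OC1=O | intermediate
4 | dimethyl oxalate | COC(=O)C(=O)OC | starting material
5 | lithium (2R)-2-tert-butyl-5-methyl-1,3-dioxol-4-olate (lithium enolate of 3) | CC1=C(O[Li])O[C@H](C(C)(C)C)O1 | intermediate
6 | methyl 2-[(2R,4S)-2-tert-butyl-4-methyl-5-oxo-1,3-dioxolan-4-yl]-2-oxoacetate | C[C@@]1(C(=O)C(=O)OC)O[C@@H](C(C)(C)C)OC1=O | intermediate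
7 | methyl (2R)-2-[(2R,4S)-2-tert-butyl-4-methyl-5-oxo-1,3-dioxolan-4-yl]-2-hydroxybut-3-ynoate | C[C@@]1([C@](O)(C#C)C(=O)OC)O[C@@H](C(C)(C)C)OC1=O | intermediate
8 | methyl (2R)-2-[(2R,4S)-2-tert-butyl-4-methyl-5-oxo-1,3-dioxolan-4-yl]-2-(triethylsilyloxy)but-3-ynoate | C[C@@]1([C@](O[Si](CC)(CC)CC)(C#C)C(=O)OC)O[C@@H](C(C)(C)C)OC1=O | intermediate
9 | methyl (2R,3S)-2-ethynyl-3-hydroxy-4-[methoxy(methyl)amino]-3-methyl-4-oxo-2-(triethylsilyloxy)butanoate | CON(C)C(=O)[C@@](C)(O)[C@@](C#C)(O[Si](CC)(CC)CC)C(=O)OC | intermediate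
10 | methyl (2R,3S)-2-ethynyl-4-[methoxy(methyl)amino]-3-methyl-4-oxo-2,3-bis(triethylsilyloxy)butanoate | CON(C)C(=O)[C@@](C)(O[Si](CC)(CC)CC)[C@@](C#C)(O[Si](CC)(CC)CC)C(=O)OC | intermediate
11 | methyl (2R,3S)-2-ethynyl-3-methyl-4-oxo-2,3-bis(triethylsilyloxy)hex-5-ynoate (terminal ynone) | C#CC(=O)[C@@](C)(O[Si](CC)(CC)CC)[C@@](C#C)(O[Si](CC)(CC)CC)C(=O)OC | intermediate
12 | methyl (2R,3S,5E)-6-(dimethylamino)-2-ethynyl-3-methyl-4-oxo-2,3-bis(triethylsilyloxy)hex-5-enoate | CN(C)/C=C/C(=O)[C@@](C)(O[Si](CC)(CC)CC)[C@@](C#C)(O[Si](CC)(CC)CC)C(=O)OC | intermediate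
13 | (S)-2-methylbutan-1-ol | CC[C@H](C)CO | starting material
14 | (S)-2-methylbutanal | CC[C@H](C)C=O | intermediate
15 | (2E,4S)-2,4-dimethylhex-2-enal | CC[C@H](C)/C=C(C)/C=O | intermediate
16 | (2E,4E,6S)-N-methoxy-N,4,6-trimethylocta-2,4-dienamide | CC[C@H](C)/C=C(C)/C=C/C(=O)N(C)OC | intermediate
17 | lithium acetylide of 12 (lithium on the terminal alkyne carbon C4) | CN(C)/C=C/C(=O)[C@@](C)(O[Si](CC)(CC)CC)[C@@](C#C[Li])(O[Si](CC)(CC)CC)C(=O)OC | intermediate
18 | methyl (2R,3S,5E)-6-(dimethylamino)-2-[(4E,6E,8S)-6,8-dimethyl-3-oxodeca-4,6-dien-1-yn-1-yl]-3-methyl-4-oxo-2,3-bis(triethylsilyloxy)hex-5-enoate (key-step precursor) | CN(C)/C=C/C(=O)[C@@](C)(O[Si](CC)(CC)CC)[C@@](C#CC(=O)/C=C/C(C)=C/[C@@H](C)CC)(O[Si](CC)(CC)CC)C(=O)OC | intermediate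
19 | methyl (2R,3S,5Z)-6-amino-2-[(4E,6E,8S)-6,8-dimethyl-3-oxodeca-4,6-dien-1-yn-1-yl]-3-methyl-4-oxo-2,3-bis(triethylsilyloxy)hex-5-enoate (primary enaminone) | N/C=C\C(=O)[C@@](C)(O[Si](CC)(CC)CC)[C@@](C#CC(=O)/C=C/C(C)=C/[C@@H](C)CC)(O[Si](CC)(CC)CC)C(=O)OC | intermediate
20 | methyl (1R,2S)-4-(aminomethylidene)-5-[(3E,5E,7S)-5,7-dimethyl-2-oxonona-3,5-dien-1-ylidene]-2-methyl-3-oxo-1,2-bis(triethylsilyloxy)cyclopentane-1-carboxylate (aminodienone, acyl group syn to C7a) | N/C=C1/C(=O)[C@@](C)(O[Si](CC)(CC)CC)[C@@](O[Si](CC)(CC)CC)(C(=O)OC)C/1=C/C(=O)/C=C/C(C)=C/[C@@H](C)CC | intermediate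
21 | methyl (5R,6S)-3-[(1E,3E,5S)-3,5-dimethylhepta-1,3-dien-1-yl]-6-methyl-7-oxo-5,6-bis(triethylsilyloxy)-6,7-dihydro-5H-cyclopenta[c]pyridine-5-carboxylate | CC[C@H](C)/C=C(C)/C=C/c1cc2c(cn1)C(=O)[C@@](C)(O[Si](CC)(CC)CC)[C@@]2(O[Si](CC)(CC)CC)C(=O)OC | intermediate
22 | methyl (5R,6S)-3-[(1E,3E,5S)-3,5-dimethylhepta-1,3-dien-1-yl]-5,6-dihydroxy-6-methyl-7-oxo-6,7-dihydro-5H-cyclopenta[c]pyridine-5-carboxylate | CC[C@H](C)/C=C(C)/C=C/c1cc2c(cn1)C(=O)[C@@](C)(O)[C@@]2(O)C(=O)OC | target

**Step count and risks**
Total step count: 13.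
Longest linear sequence: 10 steps (steps 1–7, 11, 12 and 13, from (R)-lactic acid); the side-chain branch is steps 8–10.

Steps most likely to fail:

1. Step 12 (Proposed new method). Ammonia may add to the alkynone or the dienone before it exchanges at C1. The exocyclic double bond of 20 may settle with the acyl group turned toward C5, so that cyclodehydration stalls. The silyl ethers may solvolyse in warm acidic methanol and open the way to oxygen cyclisation. Fallback with known chemistry only, setting out from 18 and coming back at 21: the enaminone of 18 is hydrolysed with aqueous oxalic acid in THF at 0 °C to the β-keto aldehyde F1. Catalytic Cs2CO3 in MeCN then brings about the base-mediated 5-exo-dig Michael addition of this 1,3-dicarbonyl unit to the alkynone, an established way to cyclopentanes with an exocyclic enone, and gives the hydroxymethylidene cyclopentanone F2, an ene-1,5-dicarbonyl compound. Heating F2 with NH4OAc in AcOH, the classical pyridine synthesis from 1,5-dicarbonyl compounds, gives 21. The two ring closures are thus separated and the carbocycle is closed by an enolate instead of an enamine.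

2. Step 3. Facial selectivity at the C5 ketone may be poor or reversed, because magnesium can also be held by the ring oxygen or by the two carbonyls of the keto ester, and these chelates do not all expose the same face. Fallback setting out from 3 (through its enolate 5) and coming back at 7: methyl 2-oxo-4-(trimethylsilyl)but-3-ynoate F3 is made by AlCl3-mediated acylation of bis(trimethylsilyl)acetylene with methyl chlorooxoacetate. Aldol addition of enolate 5 to the ketone of F3 at −78 °C forms the C5–C6 bond directly, trans to the tert-butyl group, and gives the silylalkyne adduct F4; the face of the keto ester is then chosen in a lithium-bridged cyclic transition state and not by chelation to a pre-formed C6 centre. Bu4NF buffered with AcOH at −20 °C removes the alkyne silyl group and gives 7.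

3. Step 7. Acyl substitution at a carbonyl flanked by two silyloxy-bearing quaternary carbons may be sluggish, and forcing it may bring attack on the methyl ester or loss of the N-methoxy group. Fallback setting out from 10 and coming back at 11: iBu2AlH in CH2Cl2 at −78 °C reduces the N-methoxy-N-methylamide to the aldehyde F5, since a small hydride reaches the crowded carbonyl and the chelated adduct stops at the aldehyde stage. HC≡CMgBr adds to the unhindered aldehyde to give the propargylic alcohol F6 as a mixture of carbinol epimers. MnO2 in CH2Cl2 oxidises F6 to ynone 11, which is treated with Me2NH as in step 7.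

**Further compounds**
F1 | step 12 | methyl (2R,3S)-2-[(4E,6E,8S)-6,8-dimethyl-3-oxodeca-4,6-dien-1-yn-1-yl]-3-methyl-4,6-dioxo-2,3-bis(triethylsilyloxy)hexanoate (β-keto aldehyde, drawn as the formyl tautomer) | O=CCC(=O)[C@@](C)(O[Si](CC)(CC)CC)[C@@](C#CC(=O)/C=C/C(C)=C/[C@@H](C)CC)(O[Si](CC)(CC)CC)C(=O)OC
F2 | step 12 | methyl (1R,2S)-5-[(3E,5E,7S)-5,7-dimethyl-2-oxonona-3,5-dien-1-ylidene]-4-(hydroxymethylidene)-2-methyl-3-oxo-1,2-bis(triethylsilyloxy)cyclopentane-1-carboxylate (exocyclic geometries equilibrating) | OC=C1C(=O)[C@@](C)(O[Si](CC)(CC)CC)[C@@](O[Si](CC)(CC)CC)(C(=O)OC)C1=CC(=O)/C=C/C(C)=C/[C@@H](C)CC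
F3 | step 3 | methyl 2-oxo-4-(trimethylsilyl)but-3-ynoate | COC(=O)C(=O)C#C[Si](C)(C)C
F4 | step 3 | methyl (2R)-2-[(2R,4S)-2-tert-butyl-4-methyl-5-oxo-1,3-dioxolan-4-yl]-2-hydroxy-4-(trimethylsilyl)but-3-ynoate | C[C@@]1([C@](O)(C#C[Si](C)(C)C)C(=O)OC)O[C@@H](C(C)(C)C)OC1=O
F5 | step 7 | methyl (2R,3S)-2-ethynyl-3-methyl-4-oxo-2,3-bis(triethylsilyloxy)butanoate | O=C[C@@](C)(O[Si](CC)(CC)CC)[C@@](C#C)(O[Si](CC)(CC)CC)C(=O)OC
F6 | step 7 | methyl (2R,3R)-2-ethynyl-4-hydroxy-3-methyl-2,3-bis(triethylsilyloxy)hex-5-ynoate (both C4 epimers) | C#CC(O)[C@@](C)(O[Si](CC)(CC)CC)[C@@](C#C)(O[Si](CC)(CC)CC)C(=O)OC
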